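**Assumption:** the target SMILES has no stereocentre and no stereogenic double bond, so Polonidine A is achiral and no stereocontrol is needed. The tert-prenyl carbonate used for N-allylation is made in step 1 rather than assumed to be a catalogue item.

## Retrosynthetic overview

1. Polonidine A ⇒ cut one CH2–C3 bond. The CH2 carbon is the formyl carbon of N-tert-prenylindole-3-carbaldehyde, used with reversed polarity as a carbanion equivalent through its N–H hydrazone (N2 is lost). It is joined under Ni catalysis to the electrophilic C3 of 3-bromo-N-tert-prenylindole, giving the methylene level directly.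
2. The bromide ⇒ the same aldehyde, by Pinnick oxidation and ipso-bromodecarboxylation, so both halves come from one intermediate.
3. The aldehyde ⇒ indole-3-carbaldehyde + tert-butyl tert-prenyl carbonate (Pd-catalysed, branched-selective N-allylation). The carbonate ⇒ 2-methylbut-3-en-2-ol + Boc2O.
4. Rings: none is formed; both indole bicycles are bought intact in indole-3-carbaldehyde.

## Route

Step 1
Reactants: 1 2-methylbut-3-en-2-ol
Product: 3 tert-butyl (2-methylbut-3-en-2-yl) carbonate, via lithium alkoxide 2 (not isolated)
Conditions: n-BuLi (1.05 equiv), THF, 0 °C; then Boc2O (1.1 equiv), 0 °C → rt; H2O work-up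
Reagents that add atoms: di-tert-butyl dicarbonate (Boc2O), CC(C)(C)OC(=O)OC(=O)OC(C)(C)C
Why: The pre-formed lithium alkoxide of the hindered tertiary alcohol is acylated cleanly by Boc2O (O-tert-butoxycarbonylation), giving the ionisable tertiary allylic carbonate.

Step 2
Reactants: 4 1H-indole-3-carbaldehyde; 3 tert-butyl (2-methylbut-3-en-2-yl) carbonate
Product: 5 1-(2-methylbut-3-en-2-yl)-1H-indole-3-carbaldehyde
Conditions: [Pd(η3-C3H5)Cl]2 (2 mol %), Xantphos (5 mol %), Cs2CO3 (1 equiv), CH2Cl2, 0 °C → rt, stop at full conversion
Reagents that add atoms: none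
Why: Decarboxylative Tsuji–Trost N-allylation in which the acidic N–H of the 3-formylindole is deprotonated and the indolide attacks the 1,1-dimethylallyl–Pd(Xantphos) cation at its more substituted terminus (kinetic branched product), while the formyl group blocks C3.

(Step 2 is run on a scale that supplies both halves: about 40 % of 5 goes on to steps 3–4 and about 60 % is kept for step 5.)

Step 3
Reactants: 5 1-(2-methylbut-3-en-2-yl)-1H-indole-3-carbaldehyde
Product: 6 1-(2-methylbut-3-en-2-yl)-1H-indole-3-carboxylic acid
Conditions: NaClO2, NaH2PO4, 2-methylbut-2-ene (excess), t-BuOH/THF/H2O, rt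
Reagents that add atoms: sodium chlorite, [Na+].[O-]Cl=O
Why: Pinnick oxidation converts the aldehyde to the acid through the chlorite adduct, and the large excess of trisubstituted scavenger alkene removes HOCl before it can touch the indole or the less reactive vinyl group.

Step 4
Reactants: 6 1-(2-methylbut-3-en-2-yl)-1H-indole-3-carboxylic acid
Product: 7 3-bromo-1-(2-methylbut-3-en-2-yl)-1H-indole
Conditions: NBS (1.0 equiv), DMF, 0 °C → rt, dark; quick basic-alumina filtration, use within a day
Reagents that add atoms: N-bromosuccinimide, O=C1CCC(=O)N1Br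
Why: Halodecarboxylation by ipso-attack of Br+ at the electron-rich C3 followed by loss of CO2 to re-aromatise (Hunsdiecker-type for heteroarene acids), which is much faster than reaction at the monosubstituted alkene.

Step 5
Reactants: 5 1-(2-methylbut-3-en-2-yl)-1H-indole-3-carbaldehyde; 7 3-bromo-1-(2-methylbut-3-en-2-yl)-1H-indole
Product: 9 Polonidine A, via hydrazone 8 (not isolated)
Conditions: 5 (1.5 equiv), N2H4·H2O (1.6 equiv), THF, rt → 50 °C, 2 h; then 7 (1.0 equiv), Ni(cod)2 (10 mol %), PMe3 (20 mol %), DBU (2 equiv), 4 Å MS, THF, 60 °C, argon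
Reagents that add atoms: none
Why: Ni-catalysed deoxygenative cross-coupling of an aldehyde N–H hydrazone with an aryl bromide (Wolff–Kishner-type carbonyl umpolung), in which Ni(0) inserts into the C3–Br bond of 7, the deprotonated hydrazone 8 binds to nickel and expels N2 so the former formyl carbon arrives as a benzylic carbanion, and reductive elimination forms the CH2–C3 bond between two carbons that are both electrophilic in their parent compounds; no stereocentre is created.

## Compound list

1 | 2-methylbut-3-en-2-ol | C=CC(C)(C)O | starting material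
2 | lithium 2-methylbut-3-en-2-olate | [Li+].[O-]C(C)(C)C=C | intermediate (not isolated)
3 | tert-butyl (2-methylbut-3-en-2-yl) carbonate | C=CC(C)(C)OC(=O)OC(C)(C)C | intermediate
4 | 1H-indole-3-carbaldehyde | O=Cc1c[nH]c2ccccc12 | starting material
5 | 1-(2-methylbut-3-en-2-yl)-1H-indole-3-carbaldehyde | C=CC(C)(C)n1cc(C=O)c2ccccc21 | intermediate
6 | 1-(2-methylbut-3-en-2-yl)-1H-indole-3-carboxylic acid | C=CC(C)(C)n1cc(C(=O)O)c2ccccc21 | intermediate
7 | 3-bromo-1-(2-methylbut-3-en-2-yl)-1H-indole | C=CC(C)(C)n1cc(Br)c2ccccc21 | intermediate
8 | (E)-{[1-(2-methylbut-3-en-2-yl)-1H-indol-3-yl]methylidene}hydrazine | C=CC(C)(C)n1cc(/C=N/N)c2ccccc21 | intermediate (not isolated)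
9 | Polonidine A, bis[1-(2-methylbut-3-en-2-yl)-1H-indol-3-yl]methane | C=CC(C)(C)n1cc(Cc2cn(C(C)(C)C=C)c3ccccc23)c2ccccc21 | target

## Step count and risks

Total steps: 5. Longest linear sequence: 5 (1 → 3 → 5 → 6 → 7 → 9); 4 steps from indole-3-carbaldehyde.

**Step 5 (most likely to fail).** The reaction class is known, but this pairing of an electron-rich 3-bromoindole with a vinylogous-amide-type aldehyde hydrazone is untested. Risks are slow hydrazone formation or azine formation, sluggish oxidative addition, protodebromination of 7, and Ni(0) engaging the N-allyl or vinyl groups. The fallback keeps the reversed-polarity logic but uses a masked acyl anion. It sets out from 5, which is converted with propane-1,3-dithiol and BF3·OEt2 (CH2Cl2, 0 °C) into 2-[1-(2-methylbut-3-en-2-yl)-1H-indol-3-yl]-1,3-dithiane F1. Its metallated C2–H is arylated with 7 under Pd catalysis ([Pd(allyl)Cl]2, NiXantphos, LiN(SiMe3)2, THF, rt → 60 °C) to give 2,2-bis[1-(2-methylbut-3-en-2-yl)-1H-indol-3-yl]-1,3-dithiane F2. Radical desulfurisation with Bu3SnH/AIBN (toluene, 90 °C) then gives the methylene compound; Raney nickel is avoided because of the vinyl groups. The fallback comes back to the route at 9.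

**Step 4.** The ipso-bromodecarboxylation may be unselective (over-bromination at C2, bromination of the alkene), and 7 is light- and acid-sensitive. The fallback sets out from 6 and separates the two events. Protodecarboxylation (Ag2CO3 10 mol %, AcOH 5 mol %, DMSO, 120 °C) gives the isolable 1-(2-methylbut-3-en-2-yl)-1H-indole F3. This is brominated at C3 with NBS in THF at −78 °C and used at once, coming back to the route at 7.

**Step 2.** The branched N-tert-prenyl product can erode to the linear N-prenyl isomer by Pd-mediated re-ionisation, because the 3-formylindolide is a fair leaving group. The fallback sets out from 4 and replaces allylic substitution by oxidative N–H/alkene coupling with 2-methylbut-2-ene (Pd(OAc)2, Cu(OAc)2, AgOTf, MeCN, 35 °C). This installs the 1,1-dimethylallyl group directly and comes back to the route at 5, so this fallback makes no new compound, F0.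

## Further compounds

F1 | step 5 | 2-[1-(2-methylbut-3-en-2-yl)-1H-indol-3-yl]-1,3-dithiane | C=CC(C)(C)n1cc(C2SCCCS2)c2ccccc21
F2 | step 5 | 2,2-bis[1-(2-methylbut-3-en-2-yl)-1H-indol-3-yl]-1,3-dithiane | C=CC(C)(C)n1cc(C2(SCCCS2)c2cn(C(C)(C)C=C)c3ccccc23)c2ccccc21
F3 | step 4 | 1-(2-methylbut-3-en-2-yl)-1H-indole | C=CC(C)(C)n1ccc2ccccc21
F0 | step 2 | none | none
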